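**Strategy.** Everything rests on taking rings A and B of the ent-labdane apart together with a temporary C8–O–C13 δ-lactone, back to an open E,E-triene acid. One catalyst-controlled, proton-started polyene cyclisation with carboxyl capture makes C4–C5, C9–C10 and C8–O and sets C5, C9 and C10 (plus transient C8). It exploits the head-to-tail pattern of three trisubstituted alkenes hidden in rings A and B and the fact that tertiary C8 sits four bonds from C13, so a C13 carboxyl can trap the C8 cation. The precursor is (4E,8E)-farnesylacetic acid from farnesol. The lactone is then unfolded into the C13 methyl ketone, the 13E enoate and the C7=C8–C17–OH unit, and a C16 + C16 Wittig-built C32 acid is esterified last.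

Key step: step 4

Remark (assumption): labdane locants are used for all bicyclic compounds, and the catalyst antipode that leads to the ent series is assigned by a test cyclisation whose lactone is compared in sign of rotation with the known natural-series lactone.

**Step 1**
Reactants: 1 (2E,6E)-farnesol
Product: 2 (2E,6E)-farnesyl bromide
Conditions: PBr3 (0.4 equiv), Et2O, −10 °C
Reagents that add atoms: phosphorus tribromide, BrP(Br)Br
Why: PBr3 bromination (SN2 on the allylic phosphite ester) of the primary allylic alcohol at low temperature keeps both E alkenes and avoids allylic transposition.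

**Step 2**
Reactants: 2 (2E,6E)-farnesyl bromide
Product: 3 dimethyl 2-[(2E,6E)-farnesyl]malonate
Conditions: dimethyl malonate (2.5 equiv), NaH (2.0 equiv), THF, 0 °C → rt
Reagents that add atoms: dimethyl malonate, COC(=O)CC(=O)OC
Why: Malonic ester alkylation, in which the soft sodium malonate displaces the primary allylic bromide by SN2 (this carbon becomes C11, the new carbons C12 and C13) and the excess of malonate suppresses double alkylation.

**Step 3**
Reactants: 3 dimethyl 2-[(2E,6E)-farnesyl]malonate
Product: 5 (4E,8E)-farnesylacetic acid, via farnesylmalonic acid 4 (not isolated)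
Conditions: KOH, MeOH/H2O, 70 °C; 1 M HCl, 0 °C; then pyridine, 115 °C
Reagents that add atoms: potassium hydroxide, [K+].[OH-]
Why: Saponification followed by thermal decarboxylation of the malonic acid (malonic ester synthesis) uses only base, cold dilute aqueous acid and heat, so the acid-sensitive triene should not cyclise before the key step.

**Step 4**
Reactants: 5 (4E,8E)-farnesylacetic acid
Product: 6 ent-ambreinolide-type tricyclic δ-lactone (5R,8S,9S,10R)
Conditions: imidodiphosphorimidate acid [(3,3′-Ar2-BINOL)P(=NSO2CF3)]2NH (3 mol %, Ar = bulky aryl, antipode for the ent series), (CF3)3COH/CH2Cl2, −30 °C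
Reagents that add atoms: none
Why: Proposed new method: the confined chiral acid protonates C3 of the terminal isopropylidene of the chair–chair folded acid, the C5=C10 alkene adds through C5 to the C4 cation, the C8=C9 alkene adds through C9 to the C10 cation and the carboxyl oxygen captures the C8 cation, so that C4–C5, C9–C10 and C8–O form in one anti, Markovnikov cascade. The closest known reaction types are the enantioselective cyclisation of (3E,7E)-homofarnesol to the ambrox ether with imidodiphosphorimidate acids in fluorinated alcohols and the racemic protic-acid cyclisation of polyprenyl carboxylic acids to lactones. Ring A closes 6-endo-trig (C5=C10 onto C4), ring B closes 6-endo-trig (C8=C9 onto C10), and the δ-lactone closes by oxygen attack on C8, which is 6-endo with respect to the C8=C9 alkene because both alkene carbons lie in the new ring. C5, C9, C10 and transient C8 take their absolute sense from the enantiotopic face of C3=C4 that is protonated inside the catalyst cavity and their relative sense from the E geometry of both internal alkenes in the chair–chair transition state, which should give the trans ring fusion, the equatorial C9 chain and the equatorial C8–O bond. The step needs termination by oxygen instead of proton loss or arrest after ring A, and this is secured by the carboxyl group, whose two-carbon tether lets its oxygen reach C8 through a strain-free six-membered ring and which can hydrogen-bond to the catalyst anion, while the non-nucleophilic fluorinated alcohol stabilises the cations without intercepting them.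

**Step 5**
Reactants: 6 tricyclic δ-lactone
Product: 7 (5R,8S,9S,10R)-8-hydroxy-14,15-dinorlabdan-13-one
Conditions: MeLi (1.05 equiv), THF, −78 °C; then AcOH (1.2 equiv), −78 °C → rt
Reagents that add atoms: methyllithium, [Li]C
Why: Nucleophilic acyl addition of MeLi to the δ-lactone should stop at the lithium hemiketalate at −78 °C, and the cold quench releases the methyl ketone (new methyl = C16) and the tertiary C8 alcohol without a second addition.

**Step 6**
Reactants: 7 hydroxy methyl ketone
Product: 8 tert-butyl (5R,8S,9S,10R,13E)-8-hydroxylabd-13-en-15-oate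
Conditions: (EtO)2P(O)CH2CO2tBu (3.0 equiv), NaH (2.8 equiv), THF, 0 → 65 °C; 13Z isomer removed by chromatography
Reagents that add atoms: tert-butyl diethylphosphonoacetate, CCOP(=O)(OCC)CC(=O)OC(C)(C)C
Why: Horner–Wadsworth–Emmons olefination of the unhindered methyl ketone adds C14 and C15 and should favour the 13E enoate, the deficit of NaH relative to phosphonate leaves the tertiary OH protonated so that it cannot add to the new enoate, and the tert-butyl ester (from a standard catalogue phosphonate) resists the alkoxide of step 9.

**Step 7**
Reactants: 8 tertiary hydroxy enoate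
Product: 10 tert-butyl (5R,9R,10R,13E)-labda-8(17),13-dien-15-oate, via chlorosulfite ester 9 (not isolated)
Conditions: SOCl2 (1.5 equiv), pyridine (5 equiv), CH2Cl2, −78 °C
Reagents that add atoms: none
Why: Base-induced anti elimination (E2) of the chlorosulfite, in which only the C17 methyl hydrogens of the rigid trans-decalin can align anti-periplanar with the equatorial C8–O bond, should give the exocyclic alkene and deletes the C8 stereocentre on purpose, with traces of ring-alkene isomers removed after step 8.

**Step 8**
Reactants: 10 exocyclic diene ester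
Product: 11 tert-butyl (5R,8S,9S,10R,13E)-8,17-epoxylabd-13-en-15-oate (major C8 epimer)
Conditions: mCPBA (1.1 equiv), CH2Cl2, 0 °C
Reagents that add atoms: 3-chloroperoxybenzoic acid, OOC(=O)c1cccc(Cl)c1
Why: Prilezhaev epoxidation is chemoselective for the electron-rich 1,1-disubstituted alkene over the electron-poor enoate alkene, attack anti to the axial C10 methyl should give mainly the 8S epoxide, and both epimers converge in step 9.

**Step 9**
Reactants: 11 spiro-epoxide
Product: 12 tert-butyl (5R,9S,10R,13E)-17-hydroxylabda-7,13-dien-15-oate
Conditions: Al(OiPr)3 (2 equiv), toluene, 110 °C; aq. potassium sodium tartrate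
Reagents that add atoms: none
Why: Aluminium alkoxide-mediated isomerisation of an epoxide to an allylic alcohol, in which Lewis-acid activation and syn removal of a C7 hydrogen (tertiary H9 is shielded by C10 and the side chain) should open the C8–O bond to the C7=C8 alkene with the C17 hydroxyl while the hindered tert-butyl enoate is not exchanged.

**Step 10**
Reactants: 12 allylic alcohol ester
Product: 13 tert-butyl (5R,9S,10R,13E)-17-(tert-butyldimethylsilyloxy)labda-7,13-dien-15-oate
Conditions: TBSCl, imidazole, DMF, rt
Reagents that add atoms: tert-butyldimethylsilyl chloride, CC(C)(C)[Si](C)(C)Cl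
Why: Standard silylation (TBSCl with imidazole) of the only free hydroxyl, a primary allylic one.

**Step 11**
Reactants: 13 silyl ether ester
Product: 14 (5R,9S,10R,13E)-17-(tert-butyldimethylsilyloxy)labda-7,13-dien-15-ol
Conditions: iBu2AlH (3 equiv), CH2Cl2, −78 → −20 °C; aq. potassium sodium tartrate
Reagents that add atoms: none
Why: iBu2AlH performs 1,2-reduction of the α,β-unsaturated ester to the allylic alcohol with retention of the 13E geometry, the silyl ether is inert, and the two allylic oxygens are now differentiated (C15 free, C17 silylated).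

**Step 12**
Reactants: 15 16-hydroxyhexadecanoic acid
Product: 16 benzyl 16-hydroxyhexadecanoate
Conditions: BnBr, KHCO3, DMF, 40 °C
Reagents that add atoms: benzyl bromide, BrCc1ccccc1
Why: Carboxylate O-alkylation (SN2) under bicarbonate leaves the primary alcohol untouched, and the benzyl ester is chosen so that the later hydrogenation also liberates the acid and saves a saponification step.

**Step 13**
Reactants: 16 benzyl 16-hydroxyhexadecanoate
Product: 17 benzyl 16-oxohexadecanoate
Conditions: TEMPO (10 mol %), PhI(OAc)2, CH2Cl2, rt
Reagents that add atoms: none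
Why: TEMPO/PhI(OAc)2 (oxoammonium) oxidation converts the primary alcohol into the aldehyde without over-oxidation and without touching the benzyl ester.

**Step 14**
Reactants: 18 hexadecane-1,16-diol
Product: 19 16-bromohexadecan-1-ol
Conditions: 48% aq. HBr, toluene, reflux
Reagents that add atoms: hydrogen bromide, Br
Why: Monobromination of the symmetrical diol (SN2 on the protonated alcohol) in the two-phase HBr/toluene system, in which the less polar bromo alcohol is shielded from a second substitution.

**Step 15**
Reactants: 19 16-bromohexadecan-1-ol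
Product: 20 (16-bromohexadecyloxy)(tert-butyl)dimethylsilane
Conditions: TBSCl, imidazole, CH2Cl2, rt
Reagents that add atoms: tert-butyldimethylsilyl chloride, CC(C)(C)[Si](C)(C)Cl
Why: Silylation of the remaining primary alcohol (TBSCl with imidazole) masks it for the ylide chemistry.

**Step 16**
Reactants: 20 silyl-protected bromide
Product: 21 [16-(tert-butyldimethylsilyloxy)hexadecyl]triphenylphosphonium bromide
Conditions: PPh3, iPr2NEt (cat.), MeCN, 82 °C
Reagents that add atoms: triphenylphosphine, c1ccc(cc1)P(c1ccccc1)c1ccccc1
Why: SN2 quaternisation of PPh3 by the primary bromide gives the phosphonium salt, and the amine-buffered neutral medium keeps the silyl ether.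

**Step 17**
Reactants: 21 phosphonium bromide + 17 benzyl 16-oxohexadecanoate
Product: 23 benzyl (16Z)-32-(tert-butyldimethylsilyloxy)dotriacont-16-enoate, via phosphonium ylide 22 (not isolated)
Conditions: NaN(SiMe3)2, THF, −78 °C; then 17, −78 °C → rt
Reagents that add atoms: none
Why: Wittig olefination, in which the non-stabilised ylide adds to the aldehyde far faster than to the ester at low temperature and joins C16 to C17 of the C32 chain, and the alkene geometry is irrelevant because it is hydrogenated next.

**Step 18**
Reactants: 23 benzyl C32 enoate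
Product: 24 32-(tert-butyldimethylsilyloxy)dotriacontanoic acid
Conditions: H2 (1 atm), Pd/C, EtOAc/THF, rt
Reagents that add atoms: none
Why: Heterogeneous hydrogenation saturates the alkene and hydrogenolyses the benzyl ester in the same operation, and the primary TBS ether is stable over Pd/C in a non-protic solvent.

**Step 19**
Reactants: 14 C15 allylic alcohol + 24 protected C32 acid
Product: 25 bis-TBS ether of the target ester
Conditions: DCC, DMAP (cat.), CH2Cl2, rt
Reagents that add atoms: none
Why: Steglich esterification (carbodiimide activation, DMAP acyl transfer) of the unhindered primary allylic C15 alcohol takes place at the acyl carbon, so the C15–O bond and the 13E alkene are not disturbed.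

**Step 20**
Reactants: 25 bis-TBS ether
Product: 26 target, (5R,9S,10R,13E)-17-hydroxylabda-7,13-dien-15-yl 32-hydroxydotriacontanoate (ent-labdane series)
Conditions: HF·pyridine, pyridine, THF, 0 °C → rt
Reagents that add atoms: none
Why: Fluoride-mediated cleavage of both primary TBS ethers under pyridine-buffered conditions should leave the allylic ester and both alkenes intact, and the remote 17-OH cannot take over the acyl group.

**Compound list**

1 | (2E,6E)-farnesol | CC(C)=CCC/C(C)=C/CC/C(C)=C/CO | starting material
2 | (2E,6E)-farnesyl bromide | CC(C)=CCC/C(C)=C/CC/C(C)=C/CBr | intermediate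
3 | dimethyl 2-[(2E,6E)-3,7,11-trimethyldodeca-2,6,10-trien-1-yl]malonate | CC(C)=CCC/C(C)=C/CC/C(C)=C/CC(C(=O)OC)C(=O)OC | intermediate
4 | 2-[(2E,6E)-3,7,11-trimethyldodeca-2,6,10-trien-1-yl]malonic acid (farnesylmalonic acid, not isolated) | CC(C)=CCC/C(C)=C/CC/C(C)=C/CC(C(=O)O)C(=O)O | intermediate
5 | (4E,8E)-5,9,13-trimethyltetradeca-4,8,12-trienoic acid (farnesylacetic acid) | CC(C)=CCC/C(C)=C/CC/C(C)=C/CCC(=O)O | intermediate
6 | ent-ambreinolide-type lactone: 13,8-lactone of (5R,8S,9S,10R)-8-hydroxy-14,15,16-trinorlabdan-13-oic acid; trans-decalin, C8–O and C9 chain equatorial, C8 and C10 methyls syn-axial | O=C1CC[C@@H]2[C@@](C)(O1)CC[C@@H]3C(C)(C)CCC[C@@]23C | intermediate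
7 | (5R,8S,9S,10R)-8-hydroxy-14,15-dinorlabdan-13-one | CC(=O)CC[C@@H]1[C@@](C)(O)CC[C@@H]2C(C)(C)CCC[C@@]12C | intermediate
8 | tert-butyl (5R,8S,9S,10R,13E)-8-hydroxylabd-13-en-15-oate | CC(C)(C)OC(=O)/C=C(\C)CC[C@@H]1[C@@](C)(O)CC[C@@H]2C(C)(C)CCC[C@@]12C | intermediate
9 | chlorosulfite ester of 8 at the C8 oxygen (not isolated) | CC(C)(C)OC(=O)/C=C(\C)CC[C@@H]1[C@@](C)(OS(=O)Cl)CC[C@@H]2C(C)(C)CCC[C@@]12C | intermediate
10 | tert-butyl (5R,9R,10R,13E)-labda-8(17),13-dien-15-oate | CC(C)(C)OC(=O)/C=C(\C)CC[C@@H]1C(=C)CC[C@@H]2C(C)(C)CCC[C@@]12C | intermediate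
11 | tert-butyl (5R,8S,9S,10R,13E)-8,17-epoxylabd-13-en-15-oate (major epimer, oxygen on the face opposite the C10 methyl) | CC(C)(C)OC(=O)/C=C(\C)CC[C@@H]1[C@@]3(OC3)CC[C@@H]2C(C)(C)CCC[C@@]12C | intermediate
12 | tert-butyl (5R,9S,10R,13E)-17-hydroxylabda-7,13-dien-15-oate | CC(C)(C)OC(=O)/C=C(\C)CC[C@@H]1C(CO)=CC[C@@H]2C(C)(C)CCC[C@@]12C | intermediate
13 | tert-butyl (5R,9S,10R,13E)-17-(tert-butyldimethylsilyloxy)labda-7,13-dien-15-oate | CC(C)(C)OC(=O)/C=C(\C)CC[C@@H]1C(CO[Si](C)(C)C(C)(C)C)=CC[C@@H]2C(C)(C)CCC[C@@]12C | intermediate
14 | (5R,9S,10R,13E)-17-(tert-butyldimethylsilyloxy)labda-7,13-dien-15-ol | C/C(=C\CO)CC[C@@H]1C(CO[Si](C)(C)C(C)(C)C)=CC[C@@H]2C(C)(C)CCC[C@@]12C | intermediate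
15 | 16-hydroxyhexadecanoic acid | OCCCCCCCCCCCCCCCC(=O)O | starting material
16 | benzyl 16-hydroxyhexadecanoate | c1ccccc1COC(=O)CCCCCCCCCCCCCCCO | intermediate
17 | benzyl 16-oxohexadecanoate | c1ccccc1COC(=O)CCCCCCCCCCCCCCC=O | intermediate
18 | hexadecane-1,16-diol | OCCCCCCCCCCCCCCCCO | starting material
19 | 16-bromohexadecan-1-ol | OCCCCCCCCCCCCCCCCBr | intermediate
20 | (16-bromohexadecyloxy)(tert-butyl)dimethylsilane | CC(C)(C)[Si](C)(C)OCCCCCCCCCCCCCCCCBr | intermediate
21 | [16-(tert-butyldimethylsilyloxy)hexadecyl]triphenylphosphonium bromide | [Br-].CC(C)(C)[Si](C)(C)OCCCCCCCCCCCCCCCC[P+](c1ccccc1)(c1ccccc1)c1ccccc1 | intermediate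
22 | [16-(tert-butyldimethylsilyloxy)hexadecylidene]triphenylphosphorane (ylide, not isolated) | CC(C)(C)[Si](C)(C)OCCCCCCCCCCCCCCCC=P(c1ccccc1)(c1ccccc1)c1ccccc1 | intermediate
23 | benzyl (16Z)-32-(tert-butyldimethylsilyloxy)dotriacont-16-enoate | c1ccccc1COC(=O)CCCCCCCCCCCCCC/C=C\CCCCCCCCCCCCCCCO[Si](C)(C)C(C)(C)C | intermediate
24 | 32-(tert-butyldimethylsilyloxy)dotriacontanoic acid | OC(=O)CCCCCCCCCCCCCCCCCCCCCCCCCCCCCCCO[Si](C)(C)C(C)(C)C | intermediate
25 | (5R,9S,10R,13E)-17-(tert-butyldimethylsilyloxy)labda-7,13-dien-15-yl 32-(tert-butyldimethylsilyloxy)dotriacontanoate | C/C(=C\COC(=O)CCCCCCCCCCCCCCCCCCCCCCCCCCCCCCCO[Si](C)(C)C(C)(C)C)CC[C@@H]1C(CO[Si](C)(C)C(C)(C)C)=CC[C@@H]2C(C)(C)CCC[C@@]12C | intermediate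
26 | (5R,9S,10R,13E)-17-hydroxylabda-7,13-dien-15-yl 32-hydroxydotriacontanoate (CNP0264179.1) | C/C(=C\COC(=O)CCCCCCCCCCCCCCCCCCCCCCCCCCCCCCCO)CC[C@@H]1C(CO)=CC[C@@H]2C(C)(C)CCC[C@@]12C | target

**Step count.** Total: 20 steps. Longest linear sequence: 13 steps (steps 1 to 11, then 19 and 20, from farnesol).

**Steps most likely to fail**

Step 4. The protonation may discriminate poorly between the two faces of the C3=C4 alkene, or the cascade may be interrupted by proton loss after the first ring closure. The fallback sets out from 5. The acid is cyclised without chirality control by chlorosulfonic acid in 2-nitropropane at −78 °C, a known superacid-type cyclisation of polyprenyl carboxylic acids to trans-fused lactones, which should give the racemic lactone F1. The enantiomers are then separated by preparative chromatography on a chiral stationary phase (cellulose tris(3,5-dimethylphenylcarbamate)). The (5R,8S,9S,10R) enantiomer is 6, where the route is rejoined.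

Step 7. The chlorosulfite may ionise and lose a proton into the ring, which erodes the regioselectivity toward C7 or C9. The fallback sets out from 8 and no longer demands regiocontrol in the elimination. The unseparated alkene mixture, 10 together with its ring isomer tert-butyl (5R,9R,10R,13E)-labda-7,13-dien-15-oate F2, is treated with catalytic SeO2 and tBuOOH in CH2Cl2 (allylic oxidation by ene reaction and [2,3] shift). This should hydroxylate the C17 methyl of F2, the E-allylic position at the more substituted alkene terminus, and so give 12 directly. It should convert 10 into tert-butyl (5R,7S,9S,10R,13E)-7-hydroxylabda-8(17),13-dien-15-oate F3, whose C7 configuration is of no consequence. A Ph3SiOReO3-catalysed 1,3-transposition of the allylic alcohol then moves F3 to the primary alcohol with the trisubstituted ring alkene. The route is rejoined at 12, and 11 is bypassed.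

Step 9. The proton may be removed from C9 instead of C7, the activated epoxide may undergo a 1,2-hydride shift, or the alkoxide may attack the enoate. The fallback sets out from 10 and avoids the epoxide by a Schenck ene reaction. Photooxygenation (O2, tetraphenylporphyrin, visible light, CH2Cl2, 0 °C) should add singlet oxygen to C17 of the exocyclic alkene with transfer of an axial C7 hydrogen and shift of the alkene into the ring. The product is the allylic hydroperoxide tert-butyl (5R,9S,10R,13E)-17-hydroperoxylabda-7,13-dien-15-oate F4; the enoate alkene is inert to singlet oxygen. F4 is reduced in the same flask with PPh3 to 12, where the route continues.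

**Further compounds**

F1 | step 4 | racemic lactone (6 and its enantiomer, 1:1) | O=C1CC[C@@H]2[C@@](C)(O1)CC[C@@H]3C(C)(C)CCC[C@@]23C.O=C1CC[C@H]2[C@](C)(O1)CC[C@H]3C(C)(C)CCC[C@]23C
F2 | step 7 | tert-butyl (5R,9R,10R,13E)-labda-7,13-dien-15-oate | CC(C)(C)OC(=O)/C=C(\C)CC[C@@H]1C(C)=CC[C@@H]2C(C)(C)CCC[C@@]12C
F3 | step 7 | tert-butyl (5R,7S,9S,10R,13E)-7-hydroxylabda-8(17),13-dien-15-oate | CC(C)(C)OC(=O)/C=C(\C)CC[C@@H]1C(=C)[C@@H](O)C[C@@H]2C(C)(C)CCC[C@@]12C
F4 | step 9 | tert-butyl (5R,9S,10R,13E)-17-hydroperoxylabda-7,13-dien-15-oate | CC(C)(C)OC(=O)/C=C(\C)CC[C@@H]1C(COO)=CC[C@@H]2C(C)(C)CCC[C@@]12C
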